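## Retrosynthetic overview

1. Target 16 ⇐ diallyl analogue 14 by twofold allyl → prenyl cross-metathesis (prenyl groups last).
2. Spiro cyclohexane of 14 ⇐ triketone 12: spiro-C–CH2 bond and the C-7' oxygen from one aerobic 6-endo radical cyclisation onto the isopropenyl group.
3. 12 ⇐ dihydropyran 11 (hydrolysis) ⇐ hetero-Diels–Alder reaction of methylidene triketone 10 (3 + CH2O) with cyclopentene 9; this key cycloaddition makes the C–CH2–C bond and the tertiary C–O bond and sets two stereocenters.
4. 9 ⇐ (R)-limonene 4 (ozonolysis, aldol ring contraction, decarbonylation); 3 ⇐ phloroacetophenone 1 (dearomatising gem-diallylation).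
5. Ring order: triketone ring and cyclopentene first, temporary dihydropyran by cycloaddition (opened again), spiro cyclohexane last.

Assumption: the acetyl triketone is written as the enol tautomer used in the target SMILES; tautomers are treated as one compound.

## Route

Step 1
Reactants: 1 phloroacetophenone (1-(2,4,6-trihydroxyphenyl)ethan-1-one)
Product: 3 2-acetyl-3-hydroxy-4,4-di(prop-2-en-1-yl)cyclohex-2-ene-1,5-dione, via mono-C-allyl phloroacetophenone 2 (not isolated)
Conditions: NaOMe (3 equiv), allyl bromide (2.2 equiv), MeOH, 0 °C to rt; chromatography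
Reagents that add atoms: allyl bromide C=CCBr
Why: Twofold base-mediated C-allylation (SN2) of the phloroglucinol polyanion, the second allyl group entering the already substituted ring carbon so that the ring is dearomatised to the acidic gem-diallyl triketone (separated from the 3,5-diallyl isomer); no stereocenter is formed.

Step 2
Reactants: 4 (R)-(+)-limonene
Product: 6 (3R)-6-oxo-3-(prop-1-en-2-yl)heptanal, via limonene ozonide 5 (not isolated)
Conditions: O3 (1.0 equiv), CH2Cl2, −78 °C; then Me2S, −78 °C to rt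
Reagents that add atoms: ozone [O-][O+]=O
Why: Chemoselective ozonolysis, the electron-rich trisubstituted ring alkene being cleaved before the isopropenyl group at −78 °C with one equivalent of ozone, and reductive work-up gives the keto aldehyde with the limonene stereocenter untouched.

Step 3
Reactants: 6 (3R)-6-oxo-3-(prop-1-en-2-yl)heptanal
Product: 8 (5S)-2-methyl-5-(prop-1-en-2-yl)cyclopent-1-ene-1-carbaldehyde, via aldol adduct 7 (not isolated)
Conditions: piperidine (0.1 equiv), AcOH (0.1 equiv), toluene, reflux, Dean–Stark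
Reagents that add atoms: none
Why: Intramolecular aldol condensation through the piperidine enamine of the aldehyde (5-exo attack on the methyl ketone, then dehydration to the conjugated enal); the stereocenter carries a hydrogen that is not acidified and is not epimerised under these buffered conditions.

Step 4
Reactants: 8 (5S)-2-methyl-5-(prop-1-en-2-yl)cyclopent-1-ene-1-carbaldehyde
Product: 9 (3R)-1-methyl-3-(prop-1-en-2-yl)cyclopent-1-ene
Conditions: [RhCl(cod)]2 (2.5 mol %), Ph2P(CH2)3PPh2 (5 mol %), diglyme, 160 °C, product distilled off with the CO stream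
Reagents that add atoms: none
Why: Rhodium-catalysed decarbonylation of the enal (Tsuji–Wilkinson type: formyl C–H insertion, CO extrusion, C–H reductive elimination) replaces CHO by H with the trisubstituted alkene left in place, and the stereocenter is not involved.

Step 5
Reactants: 3 2-acetyl-3-hydroxy-4,4-di(prop-2-en-1-yl)cyclohex-2-ene-1,5-dione, 9 (3R)-1-methyl-3-(prop-1-en-2-yl)cyclopent-1-ene
Product: 11 (1R,3aR,9aS)-5-acetyl-6-hydroxy-3a-methyl-1-(prop-1-en-2-yl)-7,7-di(prop-2-en-1-yl)-1,2,3,3a,9,9a-hexahydrocyclopenta[b]chromen-8(7H)-one, via methylidene triketone 10 (not isolated)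
Conditions: (CH2O)n (1.5 equiv), 9 (3 equiv, excess recovered), NaOAc (0.3 equiv), AcOH/1,4-dioxane 1:4, 90 °C, sealed tube
Reagents that add atoms: formaldehyde (as paraformaldehyde) C=O
Why: Knoevenagel condensation at the acidic ring CH2 gives the α-methylidene triketone, an electron-poor 1-oxadiene that undergoes an inverse-electron-demand hetero-Diels–Alder reaction with the electron-rich trisubstituted cyclopentene (expected to react faster than the branched isopropenyl or the allyl groups), CH2 bonding to the CH terminus and O to the methyl-bearing carbon, suprafacially and anti to the neighbouring isopropenyl group, which sets C-9a (S) and C-3a (R) from the limonene-derived center.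

Step 6
Reactants: 11 (1R,3aR,9aS)-5-acetyl-6-hydroxy-3a-methyl-1-(prop-1-en-2-yl)-7,7-di(prop-2-en-1-yl)-1,2,3,3a,9,9a-hexahydrocyclopenta[b]chromen-8(7H)-one
Product: 12 2-acetyl-3,5-dihydroxy-4-{[(1S,2R,5R)-2-hydroxy-2-methyl-5-(prop-1-en-2-yl)cyclopentyl]methyl}-6,6-di(prop-2-en-1-yl)cyclohexa-2,4-dien-1-one
Conditions: KOH (6 equiv), EtOH/H2O 1:1, 80 °C, argon; then 1 M HCl, 0 °C, to pH 4
Reagents that add atoms: water O
Why: Alkaline hydrolysis of the cyclic vinylogous ester by addition–elimination at C-4a, driven by formation of the doubly deprotonated triketone, leaves the tertiary carbinol C–O bond intact so its configuration is retained (a pyran closed through the other carbonyl oxygen would give the same product).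

Step 7
Reactants: 12 2-acetyl-3,5-dihydroxy-4-{[(1S,2R,5R)-2-hydroxy-2-methyl-5-(prop-1-en-2-yl)cyclopentyl]methyl}-6,6-di(prop-2-en-1-yl)cyclohexa-2,4-dien-1-one
Product: 14 (1R,3'R,3a'S,7'R,7a'R)-3-acetyl-3',4,7'-trihydroxy-3',7'-dimethyl-5,5-di(prop-2-en-1-yl)-1',2',3',3a',4',6',7',7a'-octahydrospiro[cyclohex-3-ene-1,5'-indene]-2,6-dione, via tertiary hydroperoxide 13 (not isolated)
Conditions: Mn(OAc)3·2H2O (0.2 equiv), air (1 atm), AcOH, 25 °C; then PPh3 (1.2 equiv); chromatography
Reagents that add atoms: dioxygen O=O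
Why: Manganese-mediated aerobic oxidative radical cyclisation in which the radical at the ring carbon between the two carbonyls closes 6-endo onto the isopropenyl group through a chair (ring fusion trans because the two cyclopentane substituents are already trans), the tertiary C-7' radical is trapped by O2 from the equatorial face because the axial face is blocked by the axial carbonyl of the new spiro center (methyl axial, oxygen equatorial), and the spiro center forms with the manganese-chelated acetyl-enol flank in the open equatorial site, a modest preference that leaves a minor spiro epimer to be separated.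

Step 8
Reactants: 14 (1R,3'R,3a'S,7'R,7a'R)-3-acetyl-3',4,7'-trihydroxy-3',7'-dimethyl-5,5-di(prop-2-en-1-yl)-1',2',3',3a',4',6',7',7a'-octahydrospiro[cyclohex-3-ene-1,5'-indene]-2,6-dione
Product: 16 (1R,3'R,3a'S,7'R,7a'R)-3-acetyl-3',4,7'-trihydroxy-3',7'-dimethyl-5,5-bis(3-methylbut-2-en-1-yl)-1',2',3',3a',4',6',7',7a'-octahydrospiro[cyclohex-3-ene-1,5'-indene]-2,6-dione, via mono-prenyl intermediate 15 (not isolated)
Conditions: second-generation Grubbs catalyst (10 mol %), 2-methyl-2-butene/CH2Cl2 1:1, 40 °C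
Reagents that add atoms: 2-methyl-2-butene CC=C(C)C
Why: Olefin cross-metathesis of both terminal allyl groups with excess 2-methyl-2-butene converts them into prenyl groups, the only other C=C being the inert tetrasubstituted enol double bond, and no stereocenter is touched.

## Compound list

1 | 1-(2,4,6-trihydroxyphenyl)ethan-1-one (phloroacetophenone) | CC(=O)c1c(O)cc(O)cc1O | starting material
2 | 1-[2,4,6-trihydroxy-3-(prop-2-en-1-yl)phenyl]ethan-1-one | CC(=O)c1c(O)cc(O)c(CC=C)c1O | intermediate
3 | 2-acetyl-3-hydroxy-4,4-di(prop-2-en-1-yl)cyclohex-2-ene-1,5-dione (enol form of the gem-diallyl triketone) | CC(=O)C1=C(O)C(CC=C)(CC=C)C(=O)CC1=O | intermediate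
4 | (R)-(+)-limonene, (4R)-1-methyl-4-(prop-1-en-2-yl)cyclohex-1-ene | CC1=CC[C@@H](CC1)C(C)=C | starting material
5 | limonene secondary ozonide (1,2,4-trioxolane across the former ring alkene, R at the isopropenyl-bearing carbon, ozonide carbons as a mixture) | CC(=C)[C@@H]1CCC2(C)OOC(C1)O2 | intermediate
6 | (3R)-6-oxo-3-(prop-1-en-2-yl)heptanal | O=CC[C@@H](CCC(C)=O)C(C)=C | intermediate
7 | (5R)-2-hydroxy-2-methyl-5-(prop-1-en-2-yl)cyclopentane-1-carbaldehyde (aldol adduct, C-1 and C-2 as a mixture) | O=CC1C(C)(O)CC[C@H]1C(C)=C | intermediate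
8 | (5S)-2-methyl-5-(prop-1-en-2-yl)cyclopent-1-ene-1-carbaldehyde | CC1=C(C=O)[C@@H](CC1)C(C)=C | intermediate
9 | (3R)-1-methyl-3-(prop-1-en-2-yl)cyclopent-1-ene | CC1=C[C@@H](CC1)C(C)=C | intermediate
10 | 2-acetyl-3-hydroxy-6-methylidene-4,4-di(prop-2-en-1-yl)cyclohex-2-ene-1,5-dione | CC(=O)C1=C(O)C(CC=C)(CC=C)C(=O)C(=C)C1=O | intermediate
11 | (1R,3aR,9aS)-5-acetyl-6-hydroxy-3a-methyl-1-(prop-1-en-2-yl)-7,7-di(prop-2-en-1-yl)-1,2,3,3a,9,9a-hexahydrocyclopenta[b]chromen-8(7H)-one (pyran cis-fused to the cyclopentane, isopropenyl trans to the ring CH2) | CC(=O)C1=C(O)C(CC=C)(CC=C)C(=O)C2=C1O[C@]3(C)CC[C@@H](C(C)=C)[C@@H]3C2 | intermediate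
12 | 2-acetyl-3,5-dihydroxy-4-{[(1S,2R,5R)-2-hydroxy-2-methyl-5-(prop-1-en-2-yl)cyclopentyl]methyl}-6,6-di(prop-2-en-1-yl)cyclohexa-2,4-dien-1-one | CC(=O)C1=C(O)C(C[C@H]2[C@@H](CC[C@@]2(C)O)C(C)=C)=C(O)C(CC=C)(CC=C)C1=O | intermediate
13 | (1R,3'R,3a'S,7'R,7a'R)-3-acetyl-7'-hydroperoxy-3',4-dihydroxy-3',7'-dimethyl-5,5-di(prop-2-en-1-yl)octahydrospiro[cyclohex-3-ene-1,5'-indene]-2,6-dione | CC(=O)C1=C(O)C(CC=C)(CC=C)C(=O)[C@]2(C[C@H]3[C@@H](CC[C@@]3(C)O)[C@](C)(OO)C2)C1=O | intermediate
14 | (1R,3'R,3a'S,7'R,7a'R)-3-acetyl-3',4,7'-trihydroxy-3',7'-dimethyl-5,5-di(prop-2-en-1-yl)octahydrospiro[cyclohex-3-ene-1,5'-indene]-2,6-dione (trans-fused hydrindane, 7'-methyl axial) | CC(=O)C1=C(O)C(CC=C)(CC=C)C(=O)[C@]2(C[C@H]3[C@@H](CC[C@@]3(C)O)[C@](C)(O)C2)C1=O | intermediate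
15 | (1R,3'R,3a'S,7'R,7a'R)-3-acetyl-3',4,7'-trihydroxy-3',7'-dimethyl-5-(3-methylbut-2-en-1-yl)-5-(prop-2-en-1-yl)octahydrospiro[cyclohex-3-ene-1,5'-indene]-2,6-dione (mixture at C-5) | CC(=O)C1=C(O)C(CC=C)(CC=C(C)C)C(=O)[C@]2(C[C@H]3[C@@H](CC[C@@]3(C)O)[C@](C)(O)C2)C1=O | intermediate
16 | (1R,3'R,3a'S,7'R,7a'R)-3-acetyl-3',4,7'-trihydroxy-3',7'-dimethyl-5,5-bis(3-methylbut-2-en-1-yl)octahydrospiro[cyclohex-3-ene-1,5'-indene]-2,6-dione | CC(=O)C1=C(O)C(CC=C(C)C)(CC=C(C)C)C(=O)[C@]2(C[C@H]3[C@@H](CC[C@@]3(C)O)[C@](C)(O)C2)C1=O | target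

## Step count and risks

Total step count: 8. Longest linear sequence: 7 steps (4 to 16, steps 2 to 8).

Steps most likely to fail:

Step 5 (hetero-Diels–Alder). The oxadiene may also add to the isopropenyl group, give ene products, or be intercepted by a second molecule of 3. The fallback sets out from enal 8 and comes back at 12, bypassing 9 and 11. Nucleophilic epoxidation of 8 (H2O2, NaOH, MeOH, 0 °C) on the face anti to the isopropenyl group gives (1S,2S,5R)-5-methyl-2-(prop-1-en-2-yl)-6-oxabicyclo[3.1.0]hexane-1-carbaldehyde F1. SmI2 (THF/MeOH, −78 °C) cleaves the α C–O bond to give (1S,2R,5R)-2-hydroxy-2-methyl-5-(prop-1-en-2-yl)cyclopentane-1-carbaldehyde F2, whose epimerisable C-1 settles trans to both neighbouring carbon substituents. Condensation of F2 with 3 in the presence of Hantzsch ester and piperidinium acetate (CH2Cl2, rt) gives the alkylidene triketone F3, which is reduced in situ by hydride transfer to 12.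

Step 6 (opening of the pyran). Hydroxide attack on the anionic vinylogous ester may be slow, and hot alkali may cleave the acetyl group. The fallback sets out from 11 and comes back at 14 without a separate opening step. 11 is taken directly into the manganese/air oxidation in AcOH/H2O 9:1 at 50 °C, where acid-catalysed reversible hydration of the vinylogous ester keeps a small stationary amount of 12 that is oxidised as it forms (through 13, then PPh3). This fallback makes no new compound (none F0).

Step 7 (radical cyclisation). The radical between the carbonyls may be intercepted by O2 before it cyclises, peroxide by-products may form, and the ratio of spiro epimers may be poor. The fallback sets out from 12 and comes back at 14 in two operations. Mn(OAc)3·2H2O (2.2 equiv) with Cu(OAc)2·H2O (1 equiv) in degassed AcOH closes the ring and ends by oxidative elimination to (1R,3'R,3a'S,7a'R)-3-acetyl-3',4-dihydroxy-3'-methyl-7'-methylidene-5,5-di(prop-2-en-1-yl)octahydrospiro[cyclohex-3-ene-1,5'-indene]-2,6-dione F4, at which stage the spiro epimers are separated. Hydration with Co(acac)2 (cat.), PhSiH3 and O2 in i-PrOH (hydrogen-atom transfer to the 1,1-disubstituted alkene in preference to the allyl groups, O2 trapping from the equatorial face) then gives 14.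

Further compounds
F1 | step 5 | (1S,2S,5R)-5-methyl-2-(prop-1-en-2-yl)-6-oxabicyclo[3.1.0]hexane-1-carbaldehyde | O=C[C@@]12O[C@]1(C)CC[C@H]2C(C)=C
F2 | step 5 | (1S,2R,5R)-2-hydroxy-2-methyl-5-(prop-1-en-2-yl)cyclopentane-1-carbaldehyde | O=C[C@H]1[C@@H](CC[C@@]1(C)O)C(C)=C
F3 | step 5 | 2-acetyl-3-hydroxy-6-{[(1S,2R,5R)-2-hydroxy-2-methyl-5-(prop-1-en-2-yl)cyclopentyl]methylidene}-4,4-di(prop-2-en-1-yl)cyclohex-2-ene-1,5-dione | CC(=O)C1=C(O)C(CC=C)(CC=C)C(=O)C(=C[C@H]2[C@@H](CC[C@@]2(C)O)C(C)=C)C1=O
F0 | step 6 | none | none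
F4 | step 7 | (1R,3'R,3a'S,7a'R)-3-acetyl-3',4-dihydroxy-3'-methyl-7'-methylidene-5,5-di(prop-2-en-1-yl)octahydrospiro[cyclohex-3-ene-1,5'-indene]-2,6-dione | CC(=O)C1=C(O)C(CC=C)(CC=C)C(=O)[C@]2(C[C@H]3[C@@H](CC[C@@]3(C)O)C(=C)C2)C1=O
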